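Ring B of this cis-fused eremophilane holds the C8 carbonyl directly beside the isopropenyl-bearing C7. That vicinal pair is the retron of a carbonyl-ene reaction, so the plan rests on cutting C7–C8. One Lewis-acid-promoted type I ene cyclisation of aldehyde 19 forms C7–C8, closes ring B, sets C7 and C8 and generates the C11=C12 isopropenyl group. The precursor is a fully decorated ring A cyclohexane: 3α-OTBS, 4β-methyl, quaternary C5 (β-methyl, α-prenyl) and, cis to the prenyl group, a C10 α-silyloxyacetaldehyde arm (C9, C8). Ring A is relayed from enone 1; C10 comes from a Claisen shift, C9 from an enolate hydroxylation.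

Key step: step 12

Remark on the chemistry: eremophilane numbering is used for every intermediate. β is the face of the C4 and C5 methyl groups and α is the opposite face. In enone 1, C4 becomes C3, C3 becomes C4, C2 becomes C5 and C1 becomes C10, and its R configuration corresponds to 3α. Enantiopure 1 is assumed to be purchasable.

Step 1
Reactants: 1 (R)-4-(tert-butyldimethylsilyloxy)cyclohex-2-en-1-one
Product: 2 (R)-4-(tert-butyldimethylsilyloxy)-2-iodocyclohex-2-en-1-one
Conditions: I2, pyridine, CH2Cl2, 0 °C → rt
Reagents that add atoms: iodine, II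
Why: Pyridine-mediated α-iodination of a cyclic enone (conjugate addition of pyridine, iodination of the enolate, elimination) is routine for 4-silyloxycyclohexenones and does not touch the carbinol centre that becomes C3.

Step 2
Reactants: 2 (R)-4-(tert-butyldimethylsilyloxy)-2-iodocyclohex-2-en-1-one
Product: 3 (R)-4-(tert-butyldimethylsilyloxy)-2-methylcyclohex-2-en-1-one
Conditions: Me4Sn, Pd2(dba)3 (cat.), AsPh3 (cat.), CuI (cat.), NMP, 60 °C
Reagents that add atoms: tetramethylstannane, C[Sn](C)(C)C
Why: The Stille coupling of an α-iodoenone runs under neutral conditions, so γ-deprotonation cannot erode C3, and it places the future C5 methyl group on the enone α-carbon.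

Step 3
Reactants: 3 (R)-4-(tert-butyldimethylsilyloxy)-2-methylcyclohex-2-en-1-one; 4 1-bromo-3-methylbut-2-ene
Product: 6 (2R,3R,4R)-4-(tert-butyldimethylsilyloxy)-2,3-dimethyl-2-(3-methylbut-2-en-1-yl)cyclohexan-1-one, via lithium enolate 5 (not isolated)
Conditions: MeLi, CuI, Et2O, 0 °C; 3, −78 °C; then 4, HMPA, −78 °C → rt
Reagents that add atoms: lithium dimethylcuprate, [Li+].C[Cu-]C; prenyl bromide 4, CC(C)=CCBr
Why: In this tandem cuprate conjugate addition and enolate alkylation the Gilman reagent attacks C4 anti to the neighbouring silyl ether (4β-methyl, trans to 3α-O) and gives the tetrasubstituted enolate 5 regiospecifically, and 5, whose C4 methyl is pseudoaxial to escape A(1,2) strain, should take the allylic bromide on the opposite α face (cis 4,5-dimethyl pattern, as with 2,3-dimethylcyclohexanone enolates).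

Step 4
Reactants: 6 (2R,3R,4R)-4-(tert-butyldimethylsilyloxy)-2,3-dimethyl-2-(3-methylbut-2-en-1-yl)cyclohexan-1-one
Product: 8 (4R,5R,6R)-4-(tert-butyldimethylsilyloxy)-5,6-dimethyl-6-(3-methylbut-2-en-1-yl)cyclohex-2-en-1-one, via trimethylsilyl enol ether 7 (not isolated)
Conditions: TMSOTf, Et3N, CH2Cl2, 0 °C; then Pd(OAc)2, MeCN, rt
Reagents that add atoms: none
Why: In this Saegusa–Ito dehydrogenation C5 is quaternary, so silylation can only give the C1=C10 enol ether, and palladation followed by β-hydride elimination installs the C1=C2 bond without affecting the isolated prenyl alkene.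

Step 5
Reactants: 8 (4R,5R,6R)-4-(tert-butyldimethylsilyloxy)-5,6-dimethyl-6-(3-methylbut-2-en-1-yl)cyclohex-2-en-1-one
Product: 9 1α,2α-epoxy ketone (epoxide cis to 3α-OTBS and trans to 4β-methyl)
Conditions: 30% H2O2, NaOH (cat.), MeOH, 0 °C
Reagents that add atoms: hydrogen peroxide, OO
Why: In this Weitz–Scheffer epoxidation the ring is held in the half-chair with equatorial 3-OTBS, 4-methyl and prenyl groups (the flipped form would put OTBS and prenyl syn-axial), so hydroperoxide should add along the axial trajectory at C2 from the α face, trans to the C4 methyl as in the epoxidation of carvone, while the electron-rich prenyl alkene is inert to the nucleophilic oxidant.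

Step 6
Reactants: 9 1α,2α-epoxy ketone
Product: 11 (1R,4S,5R,6S)-6-(tert-butyldimethylsilyloxy)-4,5-dimethyl-4-(3-methylbut-2-en-1-yl)cyclohex-2-en-1-ol (2α-ol with C1=C10), via epoxy hydrazone 10 (not isolated)
Conditions: N2H4·H2O, AcOH (cat.), MeOH, 0 °C → rt, Ar
Reagents that add atoms: none
Why: In the Wharton transposition hydrazone 10 opens the epoxide at C1 and loses nitrogen while the C2–O bond is never broken, so the 2α configuration is carried over, and carbonyl groups next to a quaternary carbon (4,4-dimethyl-1,2-epoxy-3-ketones of the triterpene series) are known to react.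

Step 7
Reactants: 11 2α-allylic alcohol; 12 triethyl orthoacetate
Product: 14 ethyl (3α-OTBS-4β,5β-dimethyl-5α-prenylcyclohex-1-en-10α-yl)acetate, via mixed ketene acetal 13 (not isolated)
Conditions: 12 (excess), EtCO2H (cat.), 140 °C, removal of EtOH
Reagents that add atoms: triethyl orthoacetate 12, CC(OCC)(OCC)OCC
Why: In this Johnson–Claisen rearrangement the 2α oxygen is pseudoaxial in the preferred half-chair, so the suprafacial [3,3] shift hands the acetate unit to the α face of C10 (arm cis to prenyl, 10β-H), and an unsubstituted ketene acetal is chosen on purpose because an alkoxy-substituted one would have to react through the chair that hangs over the ring to give the right C9 configuration.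

Step 8
Reactants: 14 ethyl (3α-OTBS-4β,5β-dimethyl-5α-prenylcyclohex-1-en-10α-yl)acetate
Product: 15 ethyl (3α-OTBS-4β,5β-dimethyl-5α-prenylcyclohexan-10α-yl)acetate
Conditions: TsNHNH2, NaOAc, DME–H2O, reflux, stopped at consumption of 14
Reagents that add atoms: none
Why: Diimide reduction transfers H2 in a concerted syn fashion and is markedly faster for the cis-disubstituted ring alkene, whose β face carries only hydrogens at C3 and C10, than for the trisubstituted prenyl alkene, and ester and silyl ether are inert.

Step 9
Reactants: 15 ethyl (3α-OTBS-4β,5β-dimethyl-5α-prenylcyclohexan-10α-yl)acetate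
Product: 17 9-hydroxy ester (O9 anti to C5 when H9 is anti to H10; 9β in the later decalin), via potassium enolate 16 (not isolated)
Conditions: KHMDS, THF, −78 °C; then 2-(phenylsulfonyl)-3-phenyloxaziridine, −78 °C
Reagents that add atoms: 2-(phenylsulfonyl)-3-phenyloxaziridine, O=S(=O)(N1OC1c1ccccc1)c1ccccc1
Why: In this Davis hydroxylation of an ester enolate A(1,3) strain keeps C10–H in the enolate plane, quaternary C5 with its prenyl arm then covers one face, and the oxaziridine should attack from the C1 side, which places O9 anti to C5.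

Step 10
Reactants: 17 9-hydroxy ester
Product: 18 3α,9-bis(tert-butyldimethylsilyloxy) ethyl ester
Conditions: TBSOTf, 2,6-lutidine, CH2Cl2, 0 °C
Reagents that add atoms: tert-butyldimethylsilyl triflate, CC(C)(C)[Si](C)(C)OS(=O)(=O)C(F)(F)F
Why: Silylation with the silyl triflate copes with the hindered secondary alcohol, and a second TBS group gives a bulky, non-chelating α-substituent for step 12 that later falls together with the O3 group in one operation.

Step 11
Reactants: 18 3α,9-bis(tert-butyldimethylsilyloxy) ethyl ester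
Product: 19 ring A aldehyde (3α-OTBS, 4β-Me, 5β-Me, 5α-prenyl, 10α-CH(OTBS)CHO)
Conditions: DIBAL-H (1.1 equiv), CH2Cl2, −78 °C; Rochelle salt
Reagents that add atoms: none
Why: In the partial reduction of an ester with DIBAL-H the α-silyloxy group stabilises the tetrahedral aluminium hemiacetal at −78 °C (as with O-silyl lactates), so the aldehyde is set free only on work-up and C9 is not epimerised.

Step 12
Reactants: 19 ring A aldehyde
Product: 20 3α,9β-bis(tert-butyldimethylsilyloxy)-7β-isopropenyl-10βH-eremophil-11-en-8α-ol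
Conditions: Me2AlCl (1.2 equiv), CH2Cl2, −78 → −40 °C; Rochelle salt
Reagents that add atoms: none
Why: Me2AlCl binds the aldehyde oxygen, C7 of the prenyl alkene attacks C8 while a hydrogen of a C11 methyl group moves to oxygen through a cyclic six-centre array, and the aluminium-complexed alcohol then expels methane, which removes the proton that could start Prins-type or alkene-migration side reactions. The closest known reaction type is the type I intramolecular carbonyl-ene cyclisation of citronellal to isopulegol, here in its alkylaluminium halide version. The closure gives the six-membered ring B (C5–C6–C7–C8–C9–C10) and is exo at both π bonds, the carbonyl oxygen and C11 staying outside the new ring, so the double bond reappears as the exocyclic C11=C12 bond of the isopropenyl group. C7 is controlled by the chair that grows on the preferred ring A conformer (axial C10 arm, equatorial C5–CH2, equatorial 3-OTBS and 4-methyl): C11 has to be equatorial (7β), since an axial C11 would be syn-axial to C4. C8 is controlled by the same chair, the aluminium-bound oxygen taking the equatorial site (8α) gauche to C11 as the hydrogen transfer requires, with the equatorial, non-chelating 9-OTBS group antiperiplanar to the forming C7–C8 bond; this centre is erased in step 13. The step needs ene selectivity over methyl transfer and chloride capture and 7β selectivity; the first is secured by the cis arrangement of the two arms on ring A, the fully substituted C5 and the low temperature, the second by the chair, and a minor 7α isomer would end up as the equatorial 7β ketone once C8 is oxidised.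

Step 13
Reactants: 20 3α,9β-bis(tert-butyldimethylsilyloxy)-10βH-eremophil-11-en-8α-ol
Product: 21 3α,9β-bis(tert-butyldimethylsilyloxy)-10βH-eremophil-11-en-8-one
Conditions: Dess–Martin periodinane, CH2Cl2, 0 °C → rt
Reagents that add atoms: none
Why: The Dess–Martin oxidation is neutral to weakly acidic and fast for hindered secondary alcohols, so the ketone should form without enolisation, which keeps C7 and C9 intact and the C11=C12 bond out of conjugation.

Step 14
Reactants: 21 3α,9β-bis(tert-butyldimethylsilyloxy)-10βH-eremophil-11-en-8-one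
Product: 22 3α,9β-dihydroxy-10βH-eremophil-11-en-8-one
Conditions: 48% aq. HF, MeCN, 0 °C → rt
Reagents that add atoms: none
Why: Acidic fluoride desilylation removes both TBS ethers at once, and the absence of base avoids migration of the isopropenyl double bond into conjugation and enediol isomerisation of the α-ketol.

Step 15
Reactants: 22 3α,9β-dihydroxy-10βH-eremophil-11-en-8-one; 23 angelic acid
Product: 25 3α,9β-bis(angeloyloxy)-10βH-eremophil-11-en-8-one (CNP0174755.1), via mixed anhydride 24 (not isolated)
Conditions: 23, 2,4,6-Cl3C6H2COCl, Et3N (1 equiv per acid chloride), toluene, rt; then 22, 80 °C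
Reagents that add atoms: angelic acid 23, C/C=C(/C)C(=O)O
Why: The Yamaguchi-type mixed-anhydride esterification run without DMAP is the established stereoretentive way to angelates, because no nucleophilic catalyst can add to the Z-enoate and turn it into the tiglate, and since all amine is bound as its hydrochloride the base-sensitive C7–H is spared while both equatorial alcohols are acylated.

Compound list
1 | (R)-4-(tert-butyldimethylsilyloxy)cyclohex-2-en-1-one | O=C1C=C[C@H](O[Si](C)(C)C(C)(C)C)CC1 | starting material
2 | (R)-4-(tert-butyldimethylsilyloxy)-2-iodocyclohex-2-en-1-one | O=C1C(I)=C[C@H](O[Si](C)(C)C(C)(C)C)CC1 | intermediate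
3 | (R)-4-(tert-butyldimethylsilyloxy)-2-methylcyclohex-2-en-1-one | O=C1C(C)=C[C@H](O[Si](C)(C)C(C)(C)C)CC1 | intermediate
4 | 1-bromo-3-methylbut-2-ene (prenyl bromide) | CC(C)=CCBr | starting material
5 | lithium enolate (C5=C10, O-Li; 3α-OTBS, 4β-Me) | CC1=C(O[Li])CC[C@@H](O[Si](C)(C)C(C)(C)C)[C@@H]1C | intermediate
6 | (2R,3R,4R)-4-(tert-butyldimethylsilyloxy)-2,3-dimethyl-2-(3-methylbut-2-en-1-yl)cyclohexan-1-one (C10 ketone; 5β-Me, 5α-prenyl) | CC(C)=CC[C@@]1(C)C(=O)CC[C@@H](O[Si](C)(C)C(C)(C)C)[C@@H]1C | intermediate
7 | C1=C10 trimethylsilyl enol ether of 6 | CC(C)=CC[C@@]1(C)C(O[Si](C)(C)C)=CC[C@@H](O[Si](C)(C)C(C)(C)C)[C@@H]1C | intermediate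
8 | (4R,5R,6R)-4-(tert-butyldimethylsilyloxy)-5,6-dimethyl-6-(3-methylbut-2-en-1-yl)cyclohex-2-en-1-one | CC(C)=CC[C@@]1(C)C(=O)C=C[C@@H](O[Si](C)(C)C(C)(C)C)[C@@H]1C | intermediate
9 | 1α,2α-epoxide of 8 | CC(C)=CC[C@@]1(C)C(=O)[C@H]2O[C@H]2[C@@H](O[Si](C)(C)C(C)(C)C)[C@@H]1C | intermediate
10 | hydrazone of 9 | CC(C)=CC[C@@]1(C)C(=NN)[C@H]2O[C@H]2[C@@H](O[Si](C)(C)C(C)(C)C)[C@@H]1C | intermediate
11 | (1R,4S,5R,6S)-6-(tert-butyldimethylsilyloxy)-4,5-dimethyl-4-(3-methylbut-2-en-1-yl)cyclohex-2-en-1-ol (2α-ol, C1=C10) | CC(C)=CC[C@@]1(C)C=C[C@@H](O)[C@@H](O[Si](C)(C)C(C)(C)C)[C@@H]1C | intermediate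
12 | triethyl orthoacetate | CC(OCC)(OCC)OCC | starting material
13 | 2α-O-(1-ethoxyvinyl) ether of 11 (mixed ketene acetal) | CC(C)=CC[C@@]1(C)C=C[C@@H](OC(=C)OCC)[C@@H](O[Si](C)(C)C(C)(C)C)[C@@H]1C | intermediate
14 | ethyl (3α-OTBS-4β,5β-dimethyl-5α-prenylcyclohex-1-en-10α-yl)acetate | CC(C)=CC[C@@]1(C)[C@H](C=C[C@@H](O[Si](C)(C)C(C)(C)C)[C@@H]1C)CC(=O)OCC | intermediate
15 | ethyl (3α-OTBS-4β,5β-dimethyl-5α-prenylcyclohexan-10α-yl)acetate | CC(C)=CC[C@@]1(C)[C@H](CC[C@@H](O[Si](C)(C)C(C)(C)C)[C@@H]1C)CC(=O)OCC | intermediate
16 | potassium enolate of 15 (enolate geometry immaterial) | CC(C)=CC[C@@]1(C)[C@H](CC[C@@H](O[Si](C)(C)C(C)(C)C)[C@@H]1C)C=C(O[K])OCC | intermediate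
17 | 9-hydroxy ester | CC(C)=CC[C@@]1(C)[C@H](CC[C@@H](O[Si](C)(C)C(C)(C)C)[C@@H]1C)[C@@H](O)C(=O)OCC | intermediate
18 | 3α,9-bis(tert-butyldimethylsilyloxy) ethyl ester | CC(C)=CC[C@@]1(C)[C@H](CC[C@@H](O[Si](C)(C)C(C)(C)C)[C@@H]1C)[C@@H](O[Si](C)(C)C(C)(C)C)C(=O)OCC | intermediate
19 | ring A aldehyde, precursor of the key step | CC(C)=CC[C@@]1(C)[C@H](CC[C@@H](O[Si](C)(C)C(C)(C)C)[C@@H]1C)[C@@H](O[Si](C)(C)C(C)(C)C)C=O | intermediate
20 | 3α,9β-bis(tert-butyldimethylsilyloxy)-7β-isopropenyl-10βH-eremophil-11-en-8α-ol | C=C(C)[C@H]1C[C@@]2(C)[C@H](CC[C@@H](O[Si](C)(C)C(C)(C)C)[C@@H]2C)[C@@H](O[Si](C)(C)C(C)(C)C)[C@@H]1O | intermediate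
21 | 3α,9β-bis(tert-butyldimethylsilyloxy)-10βH-eremophil-11-en-8-one | C=C(C)[C@H]1C[C@@]2(C)[C@H](CC[C@@H](O[Si](C)(C)C(C)(C)C)[C@@H]2C)[C@@H](O[Si](C)(C)C(C)(C)C)C1=O | intermediate
22 | 3α,9β-dihydroxy-10βH-eremophil-11-en-8-one | C=C(C)[C@H]1C[C@@]2(C)[C@H](CC[C@@H](O)[C@@H]2C)[C@@H](O)C1=O | intermediate
23 | angelic acid, (Z)-2-methylbut-2-enoic acid | C/C=C(/C)C(=O)O | starting material
24 | angelic 2,4,6-trichlorobenzoic anhydride | C/C=C(/C)C(=O)OC(=O)c1c(Cl)cc(Cl)cc1Cl | intermediate
25 | 3α,9β-bis(angeloyloxy)-10βH-eremophil-11-en-8-one (CNP0174755.1) | C=C(C)[C@H]1C[C@@]2(C)[C@H](CC[C@@H](OC(=O)/C(C)=C\C)[C@@H]2C)[C@@H](OC(=O)/C(C)=C\C)C1=O | target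

Total step count: 15. Longest linear sequence: 15 steps (1 → 25). Compounds 4, 12 and 23 are used as bought.

Steps most likely to fail

**Step 12.**
- What may go wrong: hydrogen transfer may lose out to methyl transfer from aluminium to the aldehyde, to chloride capture at the developing C11 cation, or to silyl migration from O9 to O8.
- Fallback (sets out from 18, comes back at 20): the same C7–C8 bond would be made by a metal-mediated allylation instead of a pericyclic process.
- Selenium-catalysed ene-type chlorination of the prenyl group of 18 (NCS, cat. PhSeCl, CH2Cl2) should give the rearranged secondary allylic chloride F1, a C7 epimer mixture that already carries the isopropenyl unit.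
- DIBAL-H at −78 °C converts it into chloro aldehyde F2.
- CrCl2 in THF (Nozaki–Hiyama allylation) reduces the C–Cl bond to the primary allylchromium(III) species F3. This adds to the aldehyde through its γ-carbon C7 in a chair array and delivers 20.

**Step 3.**
- What may go wrong: facial selectivity of the alkylation may be eroded, because in the reactive half-chair the 3-OTBS group is syn-axial to the electrophile that approaches the α face. Proton transfer or O-alkylation may also compete in the copper-containing medium.
- Fallback (sets out from 3, comes back at 6): C5 would be set under catalyst control.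
- Enolate 5, generated as in step 3, is trapped with allyl chloroformate to give allyl enol carbonate F4.
- Decarboxylative asymmetric Tsuji allylation follows (Pd2(dba)3, t-Bu-PHOX, THF). The ligand enantiomer that sends allyl to the α face is expected to be S, by analogy with 2-methylcyclohexanone substrates. This gives α-allyl ketone F5.
- Cross-metathesis with 2-methylbut-2-ene (second-generation Grubbs catalyst) turns allyl into prenyl and gives 6.

**Step 5.**
- What may go wrong: attack of hydroperoxide anti to the silyl ether (β face) may compete with the axial α attack, which would invert C2 and, through the Claisen shift, C10.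
- Fallback (sets out from 8, comes back at 11): the β pathway would be accepted and C2 corrected by substitution.
- A bulky oxidant (t-BuOOH, Triton B) pushes the epoxidation to 1β,2β-epoxy ketone F6.
- Hydrazine converts it via its hydrazone F7 into 2β-alcohol F8.
- Mitsunobu reaction with acetic acid (PPh3, DIAD) inverts C2 and gives 2α-acetate F9. SN2′ attack is blocked because C10 is neopentyl.
- DIBAL-H at −78 °C removes the acetyl group without generating a free alkoxide next to the silyl ether and gives 11.

Further compounds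
F1 | step 12 | ethyl ester with 7-chloro-11(12)-ene side chain (C7 epimers) | C=C(C)C(Cl)C[C@@]1(C)[C@H](CC[C@@H](O[Si](C)(C)C(C)(C)C)[C@@H]1C)[C@@H](O[Si](C)(C)C(C)(C)C)C(=O)OCC
F2 | step 12 | chloro aldehyde (C7 epimers) | C=C(C)C(Cl)C[C@@]1(C)[C@H](CC[C@@H](O[Si](C)(C)C(C)(C)C)[C@@H]1C)[C@@H](O[Si](C)(C)C(C)(C)C)C=O
F3 | step 12 | primary allylchromium(III) dichloride | Cl[Cr](Cl)CC(C)=CC[C@@]1(C)[C@H](CC[C@@H](O[Si](C)(C)C(C)(C)C)[C@@H]1C)[C@@H](O[Si](C)(C)C(C)(C)C)C=O
F4 | step 3 | allyl enol carbonate of the C5=C10 enolate | CC1=C(OC(=O)OCC=C)CC[C@@H](O[Si](C)(C)C(C)(C)C)[C@@H]1C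
F5 | step 3 | 5α-allyl-4β,5β-dimethyl-3α-OTBS-cyclohexan-10-one | C=CC[C@@]1(C)C(=O)CC[C@@H](O[Si](C)(C)C(C)(C)C)[C@@H]1C
F6 | step 5 | 1β,2β-epoxide of 8 | CC(C)=CC[C@@]1(C)C(=O)[C@@H]2O[C@@H]2[C@@H](O[Si](C)(C)C(C)(C)C)[C@@H]1C
F7 | step 5 | hydrazone of F6 | CC(C)=CC[C@@]1(C)C(=NN)[C@@H]2O[C@@H]2[C@@H](O[Si](C)(C)C(C)(C)C)[C@@H]1C
F8 | step 5 | 2β-allylic alcohol (C2 epimer of 11) | CC(C)=CC[C@@]1(C)C=C[C@H](O)[C@@H](O[Si](C)(C)C(C)(C)C)[C@@H]1C
F9 | step 5 | 2α-acetate of 11 | CC(C)=CC[C@@]1(C)C=C[C@@H](OC(C)=O)[C@@H](O[Si](C)(C)C(C)(C)C)[C@@H]1C
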